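## Retrosynthetic overview

1. Target 20 ⇐ six-fold O-demethylation of the (S)-hexamethyl ether 19 ⇐ chiral-phase resolution of racemic dimer 18.
2. 18 ⇐ oxidative C–O dehydrodimerisation of two molecules of 2-ethyl-3-hydroxy-5,6,8-trimethoxy-1,4-naphthoquinone 17; one half stays a quinone, the other becomes the 2,2-disubstituted 1,3,4-trione.
3. 17 ⇐ autoxidation of naphthalene-1,3-diol 15 ⇐ intramolecular Friedel–Crafts acylation of β-keto ester 14, which closes the second ring onto the benzene ring.
4. 14 ⇐ oxidation of aldol 13 ⇐ intermolecular aldol addition of the ethyl butanoate enolate to arylacetaldehyde 10 (key C–C bond, C2–C3 of the future quinone ring).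
5. 10 ⇐ allylarene 8 ⇐ vanillin 1 (O-allylation, Claisen, Dakin, methylation). Ring order: benzenoid ring (from vanillin), then the enol/quinone ring, then the trione ring by oxidation during dimerisation.

Assumption: the stereocentre is (S) by CIP (O > C3 > C1 > ethyl), and because the radical dimerisation offers no handle for asymmetric induction, the single enantiomer is obtained by chromatographic resolution of 18 and assigned by ECD/TDDFT or X-ray.

## Route

Step 1
Reactants: 1 vanillin (4-hydroxy-3-methoxybenzaldehyde); 2 allyl bromide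
Product: 3 4-(allyloxy)-3-methoxybenzaldehyde
Conditions: K2CO3, acetone, reflux
Reagents that add atoms: none
Why: Williamson ether synthesis (SN2 of the phenoxide on a primary allylic bromide); the aldehyde is inert to carbonate.

Step 2
Reactants: 3 4-(allyloxy)-3-methoxybenzaldehyde
Product: 5 3-allyl-4-hydroxy-5-methoxybenzaldehyde, via ortho-allyl cyclohexadienone 4 (not isolated)
Conditions: N,N-diethylaniline, 200 °C, N2
Reagents that add atoms: none
Why: Aromatic Claisen rearrangement ([3,3]) can only deliver the allyl group to the one free ortho position, and the dienone re-aromatises by enolisation.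

Step 3
Reactants: 5 3-allyl-4-hydroxy-5-methoxybenzaldehyde
Product: 7 2-allyl-6-methoxybenzene-1,4-diol, via aryl formate 6 (not isolated)
Conditions: 30% H2O2 (1.2 equiv), NaOH (1.1 equiv), THF/H2O, 0 °C → rt, N2; then 1 M HCl
Reagents that add atoms: hydrogen peroxide, OO
Why: Dakin oxidation, in which the para-phenoxide drives aryl migration and the formate is saponified in situ, while the isolated alkene is inert to alkaline peroxide.

Step 4
Reactants: 7 2-allyl-6-methoxybenzene-1,4-diol
Product: 8 1-allyl-2,3,5-trimethoxybenzene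
Conditions: MeI (3 equiv), K2CO3, DMF, rt, N2
Reagents that add atoms: iodomethane, CI
Why: Double Williamson O-methylation of the air-sensitive hydroquinone fixes the 1,2,4-trioxygenation pattern; carbonate is too weak to isomerise the allyl group.

Step 5
Reactants: 8 1-allyl-2,3,5-trimethoxybenzene
Product: 10 2-(2,3,5-trimethoxyphenyl)acetaldehyde, via vicinal diol 9 (not isolated)
Conditions: OsO4 (2 mol%), NaIO4 (4 equiv), 2,6-lutidine, dioxane/H2O 3:1, rt; crude aldehyde used at once
Reagents that add atoms: osmium tetroxide, O=[Os](=O)(=O)=O; sodium periodate, [Na+].[O-]I(=O)(=O)=O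
Why: Lemieux–Johnson oxidative cleavage (catalytic dihydroxylation, then periodate glycol cleavage) removes only the terminal CH2 and leaves the methoxyarene untouched.

Step 6
Reactants: 10 2-(2,3,5-trimethoxyphenyl)acetaldehyde; 11 ethyl butanoate
Product: 13 ethyl 2-ethyl-3-hydroxy-4-(2,3,5-trimethoxyphenyl)butanoate (racemic diastereomer mixture), via lithium enolate of ethyl butanoate 12 (not isolated)
Conditions: LDA (1.5 equiv), THF, −78 °C; then 10, −78 °C, 30 min; AcOH quench at −78 °C
Reagents that add atoms: none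
Why: Intermolecular aldol addition of a preformed lithium ester enolate, where addition at −78 °C outruns enolisation of the aldehyde; the two new stereocentres form unselectively but are both erased in steps 7–9.

Step 7
Reactants: 13 ethyl 2-ethyl-3-hydroxy-4-(2,3,5-trimethoxyphenyl)butanoate
Product: 14 ethyl 2-ethyl-3-oxo-4-(2,3,5-trimethoxyphenyl)butanoate
Conditions: Dess–Martin periodinane (1.3 equiv), CH2Cl2, 0 °C → rt
Reagents that add atoms: none
Why: Dess–Martin oxidation of a secondary alcohol to the β-keto ester under neutral, non-enolising conditions that do not touch the electron-rich arene.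

Step 8
Reactants: 14 ethyl 2-ethyl-3-oxo-4-(2,3,5-trimethoxyphenyl)butanoate
Product: 15 2-ethyl-5,6,8-trimethoxynaphthalene-1,3-diol
Conditions: conc. H2SO4, 0 °C → rt, 1 h; ice quench, work-up under N2, crude solid used at once
Reagents that add atoms: none
Why: Intramolecular Friedel–Crafts acylation by the protonated ester at the only free position ortho to the side chain (ortho and para to two OMe groups), followed by enolisation to the aromatic naphthalenediol.

Step 9
Reactants: 15 2-ethyl-5,6,8-trimethoxynaphthalene-1,3-diol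
Product: 17 2-ethyl-3-hydroxy-5,6,8-trimethoxynaphthalene-1,4-dione, via C4-hydroperoxide 16 (not isolated)
Conditions: O2 (1 atm), KOH, MeOH/H2O, 0 °C → rt; then 1 M HCl
Reagents that add atoms: dioxygen, O=O
Why: Base-mediated autoxidation of the electron-rich naphtholate at C4 (para to O-1), with loss of water from the hydroperoxide, gives the 2-hydroxy-1,4-quinone, which is stable as its anion.

Step 10
Reactants: 17 2-ethyl-3-hydroxy-5,6,8-trimethoxynaphthalene-1,4-dione (two molecules)
Product: 18 2-ethyl-3-[(2-ethyl-5,6,8-trimethoxy-1,3,4-trioxo-1,2,3,4-tetrahydronaphthalen-2-yl)oxy]-5,6,8-trimethoxynaphthalene-1,4-dione (racemic)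
Conditions: PbO2 (1.5 equiv), AcOH, rt, dark, 1 h; filter through Celite
Reagents that add atoms: none
Why: One-electron oxidation of the acidic enol gives a radical delocalised over O-3 and C-2, and O–C combination of two radicals is the known "lapachol peroxide"-type dehydrodimerisation of 3-alkyl-2-hydroxynaphthoquinones; the quaternary centre forms as a racemate.

Step 11
Reactants: 18 racemic hexamethyl ether dimer
Product: 19 2-ethyl-3-{[(2S)-2-ethyl-5,6,8-trimethoxy-1,3,4-trioxo-1,2,3,4-tetrahydronaphthalen-2-yl]oxy}-5,6,8-trimethoxynaphthalene-1,4-dione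
Conditions: preparative HPLC on immobilised polysaccharide phase (Chiralpak IC), n-heptane/EtOAc, alcohol-free; (S)-enantiomer assigned by ECD/TDDFT
Reagents that add atoms: none
Why: Enantiomer resolution on a chiral stationary phase; the centre is quaternary with no α-hydrogen and cannot epimerise, so the (S)-enantiomer is carried on unchanged.

Step 12
Reactants: 19 (S)-hexamethyl ether dimer
Product: 20 2-ethyl-3-{[(2S)-2-ethyl-5,6,8-trihydroxy-1,3,4-trioxo-1,2,3,4-tetrahydronaphthalen-2-yl]oxy}-5,6,8-trihydroxynaphthalene-1,4-dione (CNP0325426.1)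
Conditions: BBr3 (10 equiv), CH2Cl2, −78 °C → 0 °C; ice-water quench
Reagents that add atoms: none
Why: BBr3 ether cleavage in which bromide attacks only the methyl carbons (SN2, peri-methoxy groups first through chelation to C=O); the tertiary α,α-diacyl ether can neither ionise nor undergo SN2, so the stereocentre is untouched.

## Compound list

1 | vanillin (4-hydroxy-3-methoxybenzaldehyde) | COc1cc(C=O)ccc1O | starting material
2 | allyl bromide | C=CCBr | starting material
3 | 4-(allyloxy)-3-methoxybenzaldehyde | COc1cc(C=O)ccc1OCC=C | intermediate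
4 | 5-methoxy-4-oxo-3-(prop-2-en-1-yl)cyclohexa-1,5-diene-1-carbaldehyde (racemic Claisen dienone, not isolated) | O=CC1=CC(CC=C)C(=O)C(OC)=C1 | intermediate
5 | 3-allyl-4-hydroxy-5-methoxybenzaldehyde | COc1cc(C=O)cc(CC=C)c1O | intermediate
6 | 3-allyl-4-hydroxy-5-methoxyphenyl formate (not isolated) | COc1cc(OC=O)cc(CC=C)c1O | intermediate
7 | 2-allyl-6-methoxybenzene-1,4-diol | COc1cc(O)cc(CC=C)c1O | intermediate
8 | 1-allyl-2,3,5-trimethoxybenzene | COc1cc(OC)cc(CC=C)c1OC | intermediate
9 | 3-(2,3,5-trimethoxyphenyl)propane-1,2-diol (racemic, not isolated) | COc1cc(OC)cc(CC(O)CO)c1OC | intermediate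
10 | 2-(2,3,5-trimethoxyphenyl)acetaldehyde | COc1cc(OC)cc(CC=O)c1OC | intermediate
11 | ethyl butanoate | CCCC(=O)OCC | starting material
12 | lithium enolate of ethyl butanoate (not isolated) | CCC=C(OCC)O[Li] | intermediate
13 | ethyl 2-ethyl-3-hydroxy-4-(2,3,5-trimethoxyphenyl)butanoate (racemic diastereomer mixture) | CCOC(=O)C(CC)C(O)Cc1cc(OC)cc(OC)c1OC | intermediate
14 | ethyl 2-ethyl-3-oxo-4-(2,3,5-trimethoxyphenyl)butanoate (racemic, labile α-centre) | CCOC(=O)C(CC)C(=O)Cc1cc(OC)cc(OC)c1OC | intermediate
15 | 2-ethyl-5,6,8-trimethoxynaphthalene-1,3-diol | CCc1c(O)cc2c(OC)c(OC)cc(OC)c2c1O | intermediate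
16 | 2-ethyl-4-hydroperoxy-3-hydroxy-5,6,8-trimethoxynaphthalen-1(4H)-one (racemic, not isolated) | CCC1=C(O)C(OO)c2c(OC)c(OC)cc(OC)c2C1=O | intermediate
17 | 2-ethyl-3-hydroxy-5,6,8-trimethoxynaphthalene-1,4-dione | CCC1=C(O)C(=O)c2c(OC)c(OC)cc(OC)c2C1=O | intermediate
18 | racemic 2-ethyl-3-[(2-ethyl-5,6,8-trimethoxy-1,3,4-trioxo-1,2,3,4-tetrahydronaphthalen-2-yl)oxy]-5,6,8-trimethoxynaphthalene-1,4-dione | CCC1=C(OC2(CC)C(=O)C(=O)c3c(OC)c(OC)cc(OC)c3C2=O)C(=O)c2c(OC)c(OC)cc(OC)c2C1=O | intermediate
19 | (S)-enantiomer of 18 | CCC1=C(O[C@]2(CC)C(=O)C(=O)c3c(OC)c(OC)cc(OC)c3C2=O)C(=O)c2c(OC)c(OC)cc(OC)c2C1=O | intermediate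
20 | 2-ethyl-3-{[(2S)-2-ethyl-5,6,8-trihydroxy-1,3,4-trioxo-1,2,3,4-tetrahydronaphthalen-2-yl]oxy}-5,6,8-trihydroxynaphthalene-1,4-dione | CCC1=C(O[C@]2(CC)C(=O)C(=O)c3c(O)c(O)cc(O)c3C2=O)C(=O)c2c(O)c(O)cc(O)c2C1=O | target

## Step count and risks

Total step count: 12. Longest linear sequence: 12 steps (from vanillin 1; allyl bromide 2 and ethyl butanoate 11 enter as purchased partners).

The three steps most likely to fail:

Step 6 (aldol with an easily enolised arylacetaldehyde). If the enolate mainly deprotonates 10, the fallback sets out from 10 and rejoins at 14 with a Claisen-type bond formation instead. Aldehyde 10 is oxidised (NaClO2, NaH2PO4, 2-methyl-2-butene, t-BuOH/H2O) to 2-(2,3,5-trimethoxyphenyl)acetic acid F1, which is activated with carbonyldiimidazole in THF to 1-[2-(2,3,5-trimethoxyphenyl)acetyl]imidazole F2. This is treated with potassium ethyl 2-ethylmalonate F3 (from diethyl 2-ethylmalonate, 1 equiv KOH, EtOH) in the presence of MgCl2/Et3N in MeCN. The decarboxylative (malonate half-ester) Claisen condensation tolerates the acidic benzylic protons and gives keto ester 14 directly, bypassing 13.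

Step 10 (radical dehydrodimerisation; C–C coupling or over-oxidation could compete). The fallback sets out from 17 and rejoins at 18 by a two-component ionic coupling. One portion of 17 is brominated at C2 (NBS, 1.0 equiv, CH2Cl2, 0 °C) to 2-bromo-2-ethyl-5,6,8-trimethoxynaphthalene-1,3,4(2H)-trione F4. The other portion is converted with Ag2O into silver 3-ethyl-5,6,8-trimethoxy-1,4-dioxo-1,4-dihydronaphthalen-2-olate F5. Combining F4 and F5 in dry MeCN in the dark gives silver-assisted substitution of the tertiary α-bromo-β-dicarbonyl by the quinone oxygen, so each half has a defined role, and delivers 18.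

Step 12 (six-fold BBr3 demethylation next to a trione and a vinylogous ester linkage). The fallback sets out from 17 and rejoins at 20 by deprotecting before dimerising. Monomer 17 is demethylated (BBr3, CH2Cl2, −78 °C → rt) to the robust free monomer 2-ethyl-3,5,6,8-tetrahydroxynaphthalene-1,4-dione F6. Unprotected, biomimetic one-electron oxidation (PbO2/AcOH, or Ag2O in EtOAc) couples O-3 to the ethyl-bearing carbon and gives racemic 2-ethyl-3-[(2-ethyl-5,6,8-trihydroxy-1,3,4-trioxo-1,2,3,4-tetrahydronaphthalen-2-yl)oxy]-5,6,8-trihydroxynaphthalene-1,4-dione F7. Chiral-phase HPLC with an acidified eluent then gives 20. This is less selective, because the second enolic OH and the free ring position can also couple, but no Lewis acid ever meets the dimer.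

## Further compounds

F1 | step 6 | 2-(2,3,5-trimethoxyphenyl)acetic acid | COc1cc(OC)cc(CC(=O)O)c1OC
F2 | step 6 | 1-[2-(2,3,5-trimethoxyphenyl)acetyl]imidazole | COc1cc(OC)cc(CC(=O)n2ccnc2)c1OC
F3 | step 6 | potassium ethyl 2-ethylmalonate | CCOC(=O)C(CC)C(=O)[O-].[K+]
F4 | step 10 | 2-bromo-2-ethyl-5,6,8-trimethoxynaphthalene-1,3,4(2H)-trione (racemic) | CCC1(Br)C(=O)C(=O)c2c(OC)c(OC)cc(OC)c2C1=O
F5 | step 10 | silver 3-ethyl-5,6,8-trimethoxy-1,4-dioxo-1,4-dihydronaphthalen-2-olate | CCC1=C([O-])C(=O)c2c(OC)c(OC)cc(OC)c2C1=O.[Ag+]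
F6 | step 12 | 2-ethyl-3,5,6,8-tetrahydroxynaphthalene-1,4-dione | CCC1=C(O)C(=O)c2c(O)c(O)cc(O)c2C1=O
F7 | step 12 | racemic 2-ethyl-3-[(2-ethyl-5,6,8-trihydroxy-1,3,4-trioxo-1,2,3,4-tetrahydronaphthalen-2-yl)oxy]-5,6,8-trihydroxynaphthalene-1,4-dione | CCC1=C(OC2(CC)C(=O)C(=O)c3c(O)c(O)cc(O)c3C2=O)C(=O)c2c(O)c(O)cc(O)c2C1=O
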